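## Structural features

The target is a flavone: a chromen-4-one (benzo ring A fused to pyranone ring C) with a 2,4-dihydroxyphenyl ring B on C2, hydroxyls on C5 and C7, a 3-methylbut-2-enyl group on C6 and a ten-carbon chain on C3. The chain is a geranyl unit whose 2'',3''-alkene has been dihydroxylated: C1''H2 is bonded to C3, C2'' is a secondary carbinol, C3'' is a tertiary carbinol bearing a methyl group, and the 6'',7''-alkene is intact. C2'' and C3'' are the only stereocentres; they are adjacent and (2''S,3''R), the relative arrangement that arises from anti addition of two oxygens to an E alkene. The fragile elements are the two trisubstituted alkenes, each within reach of a hydroxyl that can add to it under acid (prenyl with 5-OH or 7-OH, the 6'',7''-alkene with 3''-OH), the ionisable tertiary alcohol, the electron-rich ring B and the electrophilic C2 of the chromone. The real difficulty is twofold. C6 and C8 of ring A are each flanked by two oxygens and are nearly equivalent toward electrophiles, so direct C-prenylation cannot choose C6. The tertiary carbinol must also be set in a defined relation to C2''. The key step uses the fact that O5, held in a hydrogen bond by the C4 carbonyl and therefore the last hydroxyl to be protected, has only C6 and the ring-fusion carbon C4a as ortho neighbours, whereas C8 is ortho to O7 and O1; an allyl unit tethered to O5 can thus be passed to C6 only.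

## Logic of the disconnections

**18 to 17.** The three O–CH2OCH3 bonds on O7, O2' and O4' and the two ketal C–O bonds on O2'' and O3'' are cut. All masking groups belong to one acid-labile class, so one operation ends the synthesis, and 17 has a single free hydroxyl. The forward step must use acid weak enough not to add a phenol to the prenyl alkene or ionise the tertiary carbinol.

**17 to 16.** The C6–C1''' bond is cut and the five-carbon unit is reattached through its tertiary carbon C3''' to O5. This turns an unsolvable C6/C8 choice in C-alkylation into O-alkylation of the one free hydroxyl. The forward step must be a concerted shift, not an ionisation, which calls for a neutral medium and moderate heat.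

**16 to 15 to 13 and 14.** The O5–C3''' ether bond is cut, and the vinyl group is carried as an ethynyl group. A tertiary allyl ether cannot be made by direct displacement, whereas a tertiary propargylic halide ionises under copper catalysis and is captured by a phenoxide. This leaves 13 and the commercial five-carbon chloride 14. The forward steps must alkylate a hydrogen-bonded, hindered hydroxyl and stop the hydrogenation at the alkene.

**13 to 12 and 10.** The C3–C4 and O1–C2 bonds of ring C are cut. The molecule falls into a ring A aldehyde and a ring B alkyne that carries the whole chain with both stereocentres. Since 12 is symmetric, whichever ortho hydroxyl closes the ring leaves the other as the free 5-OH. The forward annulation must place the aryl-bearing alkyne carbon on oxygen and must tolerate the ketal, the MOM ethers and the alkene at elevated temperature.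

**12 to 11.** The O–CH2OCH3 bond at the para oxygen is cut. Only the hydroxyl that is not hydrogen-bonded to the formyl group is to be protected, which the forward step must achieve with one equivalent of reagent.

**10 to 9 to 8 and 5.** The ketal is removed, then the bond between the alkyne carbon (the future C3) and C1'' is cut. Opening an oxirane at its CH2 terminus makes this bond and releases the C2'' hydroxyl without touching either stereocentre. The forward step must attack only the CH2 terminus and cope with the free tertiary hydroxyl.

**8 to 7 to 6.** The alkyne carbon–carbon bond is cut back to an aldehyde (one-carbon homologation), and the two MOM groups are removed. The demand is a homologation under base mild enough for the MOM ethers.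

**5 to 3 to 2 to 1.** The oxirane C1''–O bond is cut back to a primary sulfonate of 3. The C3''–O bond is traced to water attacking the tertiary carbon of 2 with inversion. The oxirane of 2 is traced to tartrate-controlled epoxidation of 1, whose allylic hydroxyl singles out the 2,3-alkene. Syn epoxidation plus anti opening gives the required anti diol from an E alkene. Water must attack C3 only and with inversion, because attack at C2 would give the enantiomeric triol.

## Other disconnections considered

**Alternative 1: Parham-type closure of ring C.**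
- **Cut:** C4–C4a.
- **Forward key step:** In A2, ring A is an aryl bromide (bromine on the future C4a) linked through O1 to the Z enol ether of an α-alkylidene butyrolactone whose ring oxygen is the C2'' oxygen. t-BuLi at −78 °C would exchange bromine for lithium. The aryllithium would add to the lactone carbonyl (6-exo-trig), and collapse of the adduct would release the C2'' alkoxide and give A1.
- **In favour:** The connectivity of ring C (aryl on C2, chain on C3) is fixed by construction and does not depend on an insertion preference; on this point it is better than step 9. The closure runs cold, and the C2'' hydroxyl emerges differentiated from the silylated C3'' oxygen.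
- **Against:** A2 needs a fully substituted ring A with the prenyl group already on the right carbon, so the C6/C8 problem is moved into an arene synthesis, not solved. The tetrasubstituted enol ether must have the aryloxy group cis to the lactone carbonyl. t-BuLi meets four MOM ethers that direct ortho-lithiation, and the silyl group could migrate to the freed secondary alkoxide.
- **Comparison:** The anionic closure is mechanistically as sound as the annulation. The chosen plan obtains the prenyl position from the mechanism of step 12 and needs fewer steps than the assembly of A2 would.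

**Alternative 2: Hydroxyl-directed epoxidation on the flavone.**
- **Cut:** The C3''–O bond, followed by the C4''–C5'' bond.
- **Forward key step:** A4, a flavone that already carries the 6-prenyl group and a (2''S) allylic alcohol with an isopropenyl group, would be epoxidised by VO(acac)2 and t-BuOOH through the vanadate ester of the C2'' hydroxyl to give A3. A prenyl organometallic would then open the oxirane CH2 to complete the chain.
- **In favour:** A(1,2) strain in 2-substituted allylic alcohols is expected to favour the erythro epoxy alcohol, which is the relative configuration needed. The directed oxidant should spare the isolated prenyl alkene. The tertiary centre is set on the intact flavone, which allows late variation of the chain; on this point it is better than the chosen plan.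
- **Against:** The C2'' carbinol must first be made enantioselectively next to the chromone. The chain extension asks a prenyl metal to react at its CH2 terminus, although such reagents prefer the tertiary terminus, and in the presence of the chromone carbonyl and the C2 acceptor position. The C6 prenyl group must already be in place, so the ring A problem remains.
- **Comparison:** On stereocontrol the two plans are equal in principle (substrate-directed diastereoselection against reagent-controlled epoxidation with stereospecific opening). On chemoselectivity and step count on the valuable flavone the chosen plan is better.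

**Alternative 3: Rhodium annulation as the last skeletal step.**
- **Cut:** C3–C4 and O1–C2, with the prenyl group already on the aldehyde.
- **Forward key step:** A6 and the alkyne 10 would be joined under [Cp*RhCl2]2 with Cu(OAc)2 to give A5, which the same acid treatment would convert into the target.
- **In favour:** This is the most convergent plan. Steps 10 to 12 vanish, and no thermal rearrangement is run on the complete skeleton; in convergence and in length after the union it is better than the chosen plan. The ring-forming mechanism is the same as in step 9, so the mechanistic risk is equal.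
- **Against:** A6 must carry the prenyl group between two oxygens and have free only the ortho hydroxyl remote from it. Both ortho hydroxyls are hydrogen-bonded to the formyl group and nearly alike, so telling them apart is the C6/C8 problem in another form; closure through the wrong one would give the 8-prenyl isomer. The formyl group flanked by a MOM ether is also more hindered than in 12.
- **Comparison:** The chosen plan is better in that 12 is symmetric and one step from a commercial compound, and in that the hydrogen bond itself marks the oxygen that carries the tether.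

Key step: step 12

Remark: locants are O1–C4 (ring C), C4a–C8a (ring A), primed for ring B, C1''–C8'' for the chain counted from C3 and C1'''–C5''' for the prenyl group counted from C6. The chain descriptors (2''S,3''R) and the dioxolane descriptors (4S,5R) denote the same spatial arrangement. Compound 14 and the Ohira–Bestmann reagent are taken as purchased.

## Route

Step 1
Reactants: 1 geraniol
Product: 2 [(2S,3S)-3-methyl-3-(4-methylpent-3-enyl)oxiran-2-yl]methanol
Conditions: Ti(OiPr)4 (5 mol %), L-(+)-diethyl tartrate (6 mol %), t-BuOOH (isooctane), 4 Å MS, CH2Cl2, −20 °C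
Reagents that add atoms: tert-butyl hydroperoxide, CC(C)(C)OO
Why: Katsuki–Sharpless asymmetric epoxidation; the allylic hydroxyl binds the titanium tartrate complex, so only the 2,3-alkene reacts, and the L-(+)-tartrate should deliver oxygen to the face that gives the (2S,3S)-oxirane, while the 6,7-alkene has no directing group.

Step 2
Reactants: 2 [(2S,3S)-3-methyl-3-(4-methylpent-3-enyl)oxiran-2-yl]methanol
Product: 3 (2S,3R)-3,7-dimethyloct-6-ene-1,2,3-triol
Conditions: HClO4 (aq., cat.), THF/H2O, 0 °C
Reagents that add atoms: water, O
Why: Acid-catalysed epoxide hydrolysis; water should attack the protonated oxirane at the tertiary C3, which bears most of the positive charge, while C2 is deactivated by the neighbouring CH2OH, and backside attack inverts C3 (S to R) without breaking the C2–O bond.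

Step 3
Reactants: 3 (2S,3R)-3,7-dimethyloct-6-ene-1,2,3-triol
Product: 5 (2R)-6-methyl-2-[(2S)-oxiran-2-yl]hept-5-en-2-ol, via primary tosylate 4 (not isolated)
Conditions: TsCl, Et3N, Bu2SnO (2 mol %), CH2Cl2, 0 °C to rt; then K2CO3, MeOH, 0 °C to rt
Reagents that add atoms: none
Why: Tin-acetal-mediated monosulfonylation of the 1,2-diol selects the primary hydroxyl, and carbonate then closes the oxirane by intramolecular Williamson displacement (3-exo-tet) through the C2 oxygen, so no bond at a stereocentre is broken; the weak base hardly forms the tertiary alkoxide that a Payne isomerisation would need.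

Step 4
Reactants: 6 2,4-dihydroxybenzaldehyde
Product: 7 2,4-bis(methoxymethoxy)benzaldehyde
Conditions: MOMCl, i-Pr2NEt, CH2Cl2, 0 °C to 40 °C
Reagents that add atoms: chloromethyl methyl ether, COCCl
Why: Williamson-type acetal protection of both phenols; excess reagent and gentle warming are used because the 2-OH is hydrogen-bonded to the formyl group.

Step 5
Reactants: 7 2,4-bis(methoxymethoxy)benzaldehyde
Product: 8 1-ethynyl-2,4-bis(methoxymethoxy)benzene
Conditions: dimethyl (1-diazo-2-oxopropyl)phosphonate, K2CO3, MeOH, 0 °C to rt
Reagents that add atoms: dimethyl (1-diazo-2-oxopropyl)phosphonate, CC(=O)C(=[N+]=[N-])P(=O)(OC)OC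
Why: Seyferth–Gilbert homologation in the Ohira–Bestmann form; methanolysis releases the diazomethylphosphonate anion, which olefinates the aldehyde, and loss of N2 with a 1,2-hydrogen shift gives the terminal alkyne under base that MOM ethers tolerate.

Step 6
Reactants: 8 1-ethynyl-2,4-bis(methoxymethoxy)benzene; 5 (2R)-6-methyl-2-[(2S)-oxiran-2-yl]hept-5-en-2-ol
Product: 9 (4S,5R)-1-[2,4-bis(methoxymethoxy)phenyl]-5,9-dimethyldec-8-en-1-yne-4,5-diol
Conditions: 8 (3 equiv), n-BuLi, THF, −78 °C; BF3·OEt2; then 5, −78 °C; aq. NH4Cl
Reagents that add atoms: none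
Why: Yamaguchi–Hirao alkynylation; the boron-activated monosubstituted oxirane should be opened at its unhindered CH2 terminus in an SN2 manner, so both stereocentres of 5 pass unchanged into 9, the excess acetylide absorbs the tertiary hydroxyl proton, and MOM ethers withstand BF3·OEt2 in THF at −78 °C.

Step 7
Reactants: 9 (4S,5R)-1-[2,4-bis(methoxymethoxy)phenyl]-5,9-dimethyldec-8-en-1-yne-4,5-diol
Product: 10 (4S,5R)-4-{3-[2,4-bis(methoxymethoxy)phenyl]prop-2-ynyl}-2,2,5-trimethyl-5-(4-methylpent-3-enyl)-1,3-dioxolane
Conditions: Me2C(OMe)2, PPTS (cat.), CH2Cl2, rt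
Reagents that add atoms: 2,2-dimethoxypropane, COC(C)(C)OC
Why: Acid-catalysed transketalisation of the 1,2-diol; the weak pyridinium acid should leave the aryl MOM ethers intact, and both C–O bonds at the stereocentres are retained.

Step 8
Reactants: 11 2,4,6-trihydroxybenzaldehyde
Product: 12 2,6-dihydroxy-4-(methoxymethoxy)benzaldehyde
Conditions: MOMCl (1.05 equiv), i-Pr2NEt, THF, 0 °C
Reagents that add atoms: chloromethyl methyl ether, COCCl
Why: Selective Williamson-type protection; the para hydroxyl is the most acidic and the only one not tied to the formyl group by a hydrogen bond, so one equivalent of reagent should alkylate it alone.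

Step 9
Reactants: 12 2,6-dihydroxy-4-(methoxymethoxy)benzaldehyde; 10 (4S,5R)-4-{3-[2,4-bis(methoxymethoxy)phenyl]prop-2-ynyl}-2,2,5-trimethyl-5-(4-methylpent-3-enyl)-1,3-dioxolane
Product: 13 2-[2,4-bis(methoxymethoxy)phenyl]-5-hydroxy-7-(methoxymethoxy)-3-{[(4S,5R)-2,2,5-trimethyl-5-(4-methylpent-3-enyl)-1,3-dioxolan-4-yl]methyl}chromen-4-one
Conditions: [RhCl(cod)]2 (2.5 mol %), C5H2Ph4 (10 mol %), Cu(OAc)2·H2O (2.1 equiv), o-xylene, 130 °C, N2
Reagents that add atoms: none
Why: Rhodium-catalysed oxidative annulation of a salicylaldehyde with an internal alkyne; O–H and formyl C–H activation give a five-membered acyl rhodium phenoxide, the alkyne inserts with its aryl-bearing carbon on trivalent rhodium, and C–O reductive elimination closes ring C before Cu(OAc)2 reoxidises the metal; the two ortho hydroxyls of 12 are equivalent, so the one not used remains as the free 5-OH.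

Step 10
Reactants: 13 2-[2,4-bis(methoxymethoxy)phenyl]-5-hydroxy-7-(methoxymethoxy)-3-{[(4S,5R)-2,2,5-trimethyl-5-(4-methylpent-3-enyl)-1,3-dioxolan-4-yl]methyl}chromen-4-one; 14 3-chloro-3-methylbut-1-yne
Product: 15 2-[2,4-bis(methoxymethoxy)phenyl]-7-(methoxymethoxy)-5-(2-methylbut-3-yn-2-yloxy)-3-{[(4S,5R)-2,2,5-trimethyl-5-(4-methylpent-3-enyl)-1,3-dioxolan-4-yl]methyl}chromen-4-one
Conditions: 14 (excess), DBU, CuCl2·2H2O (1 mol %), MeCN, 0 °C to rt
Reagents that add atoms: none
Why: Copper-catalysed propargylic etherification; the copper acetylide of 14 ionises to a stabilised propargyl/allenyl cation that is captured at its tertiary carbon by the phenoxide, DBU is strong enough to break the hydrogen bond to the carbonyl, and the 5-OH is the only free hydroxyl.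

Step 11
Reactants: 15 2-[2,4-bis(methoxymethoxy)phenyl]-7-(methoxymethoxy)-5-(2-methylbut-3-yn-2-yloxy)-3-{[(4S,5R)-2,2,5-trimethyl-5-(4-methylpent-3-enyl)-1,3-dioxolan-4-yl]methyl}chromen-4-one
Product: 16 2-[2,4-bis(methoxymethoxy)phenyl]-7-(methoxymethoxy)-5-(2-methylbut-3-en-2-yloxy)-3-{[(4S,5R)-2,2,5-trimethyl-5-(4-methylpent-3-enyl)-1,3-dioxolan-4-yl]methyl}chromen-4-one
Conditions: H2 (1 atm), Pd/CaCO3 poisoned with Pb(OAc)2, quinoline, EtOAc, rt
Reagents that add atoms: none
Why: Lindlar-type semihydrogenation; the terminal alkyne binds the poisoned palladium surface far better than the trisubstituted alkene or the tetrasubstituted chromone double bond, and quinoline should stop the reduction at the vinyl group.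

Step 12
Reactants: 16 2-[2,4-bis(methoxymethoxy)phenyl]-7-(methoxymethoxy)-5-(2-methylbut-3-en-2-yloxy)-3-{[(4S,5R)-2,2,5-trimethyl-5-(4-methylpent-3-enyl)-1,3-dioxolan-4-yl]methyl}chromen-4-one
Product: 17 2-[2,4-bis(methoxymethoxy)phenyl]-5-hydroxy-7-(methoxymethoxy)-6-(3-methylbut-2-enyl)-3-{[(4S,5R)-2,2,5-trimethyl-5-(4-methylpent-3-enyl)-1,3-dioxolan-4-yl]methyl}chromen-4-one
Conditions: PhNEt2 (2 equiv), degassed toluene, 110 °C, sealed tube
Reagents that add atoms: none
Why: Aromatic Claisen rearrangement, a concerted suprafacial (3,3)-sigmatropic shift through a six-membered chair-like transition state in which the terminal CH2 (C1''') of the 2-methylbut-3-en-2-yl group bonds to C6 while the O5–C3''' bond breaks. The 6-allyl cyclohexadienone formed first should enolise at once, and the restored hydrogen bond from 5-OH to the C4 carbonyl makes the sequence irreversible. The closest known reaction type is the thermal rearrangement of aryl 1,1-dimethylallyl ethers to ortho-(3-methylbut-2-enyl)phenols, in which the gem-dimethyl group weakens the O–C bond so that about 110 °C is enough. No ring is closed and no stereocentre is formed; the (4S,5R)-dioxolane is a spectator. The selectivity needed is C6 over C8 and concerted shift over ionisation. O5 has only C6 and the ring-fusion carbon C4a as ortho positions, bonding at C4a would give a dienone that cannot enolise and can only revert, and C8 cannot be reached through a six-membered transition state from O5. N,N-Diethylaniline keeps the medium free of acid, so the tertiary ether should not ionise to a free allyl cation that would escape positional control, and the 7-OMOM group blocks later ring closure of the prenyl group on that side.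

Step 13
Reactants: 17 2-[2,4-bis(methoxymethoxy)phenyl]-5-hydroxy-7-(methoxymethoxy)-6-(3-methylbut-2-enyl)-3-{[(4S,5R)-2,2,5-trimethyl-5-(4-methylpent-3-enyl)-1,3-dioxolan-4-yl]methyl}chromen-4-one
Product: 18 2-(2,4-dihydroxyphenyl)-3-[(2S,3R)-2,3-dihydroxy-3,7-dimethyloct-6-enyl]-5,7-dihydroxy-6-(3-methylbut-2-enyl)chromen-4-one
Conditions: HCl (about 1 M, from conc. aq. HCl), MeOH, rt to 40 °C
Reagents that add atoms: none
Why: Acid-catalysed acetal exchange with methanol removes the three aryl MOM ethers and the ketal in one operation; dilute acid and mild temperature are chosen so that neither alkene is protonated, and no bond at C2'' or C3'' is broken.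

## Compound list

1 | geraniol, (2E)-3,7-dimethylocta-2,6-dien-1-ol | CC(C)=CCC/C(C)=C/CO | starting material
2 | [(2S,3S)-3-methyl-3-(4-methylpent-3-enyl)oxiran-2-yl]methanol | OC[C@@H]1O[C@@]1(C)CCC=C(C)C | intermediate
3 | (2S,3R)-3,7-dimethyloct-6-ene-1,2,3-triol | CC(C)=CCC[C@@](C)(O)[C@@H](O)CO | intermediate
4 | (2S,3R)-2,3-dihydroxy-3,7-dimethyloct-6-enyl 4-methylbenzenesulfonate | CC(C)=CCC[C@@](C)(O)[C@@H](O)COS(=O)(=O)c1ccc(C)cc1 | intermediate (not isolated)
5 | (2R)-6-methyl-2-[(2S)-oxiran-2-yl]hept-5-en-2-ol | CC(C)=CCC[C@@](C)(O)[C@@H]1CO1 | intermediate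
6 | 2,4-dihydroxybenzaldehyde | O=Cc1ccc(O)cc1O | starting material
7 | 2,4-bis(methoxymethoxy)benzaldehyde | COCOc1ccc(C=O)c(OCOC)c1 | intermediate
8 | 1-ethynyl-2,4-bis(methoxymethoxy)benzene | COCOc1ccc(C#C)c(OCOC)c1 | intermediate
9 | (4S,5R)-1-[2,4-bis(methoxymethoxy)phenyl]-5,9-dimethyldec-8-en-1-yne-4,5-diol | CC(C)=CCC[C@@](C)(O)[C@@H](O)CC#Cc1ccc(OCOC)cc1OCOC | intermediate
10 | (4S,5R)-4-{3-[2,4-bis(methoxymethoxy)phenyl]prop-2-ynyl}-2,2,5-trimethyl-5-(4-methylpent-3-enyl)-1,3-dioxolane | CC(C)=CCC[C@@](C)(OC1(C)C)[C@@H](O1)CC#Cc1ccc(OCOC)cc1OCOC | intermediate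
11 | 2,4,6-trihydroxybenzaldehyde | O=Cc1c(O)cc(O)cc1O | starting material
12 | 2,6-dihydroxy-4-(methoxymethoxy)benzaldehyde | COCOc1cc(O)c(C=O)c(O)c1 | intermediate
13 | 2-[2,4-bis(methoxymethoxy)phenyl]-5-hydroxy-7-(methoxymethoxy)-3-{[(4S,5R)-2,2,5-trimethyl-5-(4-methylpent-3-enyl)-1,3-dioxolan-4-yl]methyl}chromen-4-one | CC(C)=CCC[C@@](C)(OC3(C)C)[C@@H](O3)Cc1c(-c2ccc(OCOC)cc2OCOC)oc2cc(OCOC)cc(O)c2c1=O | intermediate
14 | 3-chloro-3-methylbut-1-yne | CC(C)(Cl)C#C | starting material
15 | 2-[2,4-bis(methoxymethoxy)phenyl]-7-(methoxymethoxy)-5-(2-methylbut-3-yn-2-yloxy)-3-{[(4S,5R)-2,2,5-trimethyl-5-(4-methylpent-3-enyl)-1,3-dioxolan-4-yl]methyl}chromen-4-one | CC(C)=CCC[C@@](C)(OC3(C)C)[C@@H](O3)Cc1c(-c2ccc(OCOC)cc2OCOC)oc2cc(OCOC)cc(OC(C)(C)C#C)c2c1=O | intermediate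
16 | 2-[2,4-bis(methoxymethoxy)phenyl]-7-(methoxymethoxy)-5-(2-methylbut-3-en-2-yloxy)-3-{[(4S,5R)-2,2,5-trimethyl-5-(4-methylpent-3-enyl)-1,3-dioxolan-4-yl]methyl}chromen-4-one | CC(C)=CCC[C@@](C)(OC3(C)C)[C@@H](O3)Cc1c(-c2ccc(OCOC)cc2OCOC)oc2cc(OCOC)cc(OC(C)(C)C=C)c2c1=O | intermediate
17 | 2-[2,4-bis(methoxymethoxy)phenyl]-5-hydroxy-7-(methoxymethoxy)-6-(3-methylbut-2-enyl)-3-{[(4S,5R)-2,2,5-trimethyl-5-(4-methylpent-3-enyl)-1,3-dioxolan-4-yl]methyl}chromen-4-one | CC(C)=CCC[C@@](C)(OC3(C)C)[C@@H](O3)Cc1c(-c2ccc(OCOC)cc2OCOC)oc2cc(OCOC)c(CC=C(C)C)c(O)c2c1=O | intermediate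
18 | 2-(2,4-dihydroxyphenyl)-3-[(2S,3R)-2,3-dihydroxy-3,7-dimethyloct-6-enyl]-5,7-dihydroxy-6-(3-methylbut-2-enyl)chromen-4-one | CC(C)=CCC[C@@](C)(O)[C@@H](O)Cc1c(-c2ccc(O)cc2O)oc2cc(O)c(CC=C(C)C)c(O)c2c1=O | target

## Step count and least certain steps

Total: 13 steps (step 3 is one flask in two stages). Longest linear sequence: 10 steps from 1 (steps 1, 2, 3, 6, 7, 9, 10, 11, 12, 13).

**Step 12 (key step).** The most likely failure is heterolysis of the crowded tertiary ether, which sits peri to the carbonyl and has an electron-poor aryloxy leaving group, in competition with the concerted shift. That would mean loss of the five-carbon unit or its uncontrolled return to the ring. Fallback, from 13 back to 17 without any rearrangement: 13 is iodinated ortho to the hydrogen-bonded hydroxyl with BnMe3N·ICl2 and CaCO3 in CH2Cl2/MeOH to give 2-[2,4-bis(methoxymethoxy)phenyl]-5-hydroxy-6-iodo-7-(methoxymethoxy)-3-{[(4S,5R)-2,2,5-trimethyl-5-(4-methylpent-3-enyl)-1,3-dioxolan-4-yl]methyl}chromen-4-one F1. Suzuki–Miyaura coupling of this iodide with commercial 3-methylbut-2-enylboronic acid pinacol ester (Pd(OAc)2, a bulky biarylphosphine chosen for bonding at the CH2 terminus, K3PO4, THF/H2O) should then give 17.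

**Step 9.** The likely failures are imperfect regiocontrol of alkyne insertion, because the aryl group is ortho-substituted and the propargylic carbon is branched, slow turnover with a chelating dihydroxy aldehyde, and erosion of the acetal groups by acetic acid at 130 °C. Fallback, from 12 and 10 back to 13 in two separate operations: hydroacylation without oxidant ([RhCl(cod)]2, dppf, Na2CO3, toluene, 110 °C; monovalent rhodium adds the formyl C–H across the alkyne with the acyl group on the CH2-bearing carbon) should give (2E)-3-[2,4-bis(methoxymethoxy)phenyl]-1-[2,6-dihydroxy-4-(methoxymethoxy)phenyl]-2-{[(4S,5R)-2,2,5-trimethyl-5-(4-methylpent-3-enyl)-1,3-dioxolan-4-yl]methyl}prop-2-en-1-one F2. Its regiochemistry can be secured before ring closure, and a Wacker-type oxidative oxa-cyclisation (Pd(TFA)2 cat., O2, DMSO, 80 °C; divalent palladium) should close ring C to 13.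

**Step 10.** The likely failures are incomplete O-alkylation of the hydrogen-bonded, peri-hindered hydroxyl and competing elimination of the tertiary chloride. Fallback, from 13 directly to 16 (15 and step 11 are bypassed): tert-butyl 2-methylbut-3-en-2-yl carbonate F3 is prepared from 2-methylbut-3-en-2-ol with n-BuLi and Boc2O. Tsuji–Trost O-allylation of 13 with this carbonate and Pd(PPh3)4 in THF at 0 °C should give 16, since the phenoxide attacks the more substituted terminus of the 1,1-dimethylallyl complex formed from zerovalent palladium.

**Step 6.** The likely failures are consumption of the reagents by the free tertiary hydroxyl, Lewis-acid-induced rearrangement of the hydroxy epoxide, and partial MOM loss. Fallback, from 2 and 8 back to 9, making the C–C bond before the epoxide is opened: 2 is converted with Tf2O and 2,6-lutidine (CH2Cl2, −78 °C) into [(2S,3S)-3-methyl-3-(4-methylpent-3-enyl)oxiran-2-yl]methyl trifluoromethanesulfonate F4. The lithium acetylide of 8 (THF/DMPU, −78 to −20 °C) displaces the triflate at the primary carbon to give (2S,3S)-2-{3-[2,4-bis(methoxymethoxy)phenyl]prop-2-ynyl}-3-methyl-3-(4-methylpent-3-enyl)oxirane F5. Hydrolysis with HClO4 (cat.) in THF/H2O at 0 °C, with inversion at the tertiary carbon, should give 9.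

**Step 2.** The likely failures are loss of stereochemical fidelity through a cation-like opening (partial retention at C3) and some attack at C2, which would lead to the enantiomer. Fallback, from 1 back to 3 without any reaction at the tertiary centre: 1 is epoxidised as in step 1 but with D-(−)-diethyl tartrate to give [(2R,3R)-3-methyl-3-(4-methylpent-3-enyl)oxiran-2-yl]methanol F6. Payne rearrangement with opening (0.5 M NaOH, t-BuOH/H2O, 70 °C) inverts C2 through the primary alkoxide, which forms 5 in equilibrium, and hydroxide opens the CH2 terminus of 5 to give 3.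

**Step 13.** The likely failures are acid-promoted addition of 5-OH or 7-OH to the prenyl alkene (chromane formation) or of 3''-OH to the 6'',7''-alkene, before the last MOM ether is gone. Fallback, from 17 to 18 in two stages without strong protic acid: TMSOTf and 2,2'-bipyridyl in MeCN at 0 °C, then water, should convert the aryl MOM ethers into phenols and leave the more hindered ketal, giving 2-(2,4-dihydroxyphenyl)-5,7-dihydroxy-6-(3-methylbut-2-enyl)-3-{[(4S,5R)-2,2,5-trimethyl-5-(4-methylpent-3-enyl)-1,3-dioxolan-4-yl]methyl}chromen-4-one F7. The ketal is then hydrolysed with AcOH/H2O (4:1) at 35 °C to give 18.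

## Further compounds

F1 | step 12 | 2-[2,4-bis(methoxymethoxy)phenyl]-5-hydroxy-6-iodo-7-(methoxymethoxy)-3-{[(4S,5R)-2,2,5-trimethyl-5-(4-methylpent-3-enyl)-1,3-dioxolan-4-yl]methyl}chromen-4-one | CC(C)=CCC[C@@](C)(OC3(C)C)[C@@H](O3)Cc1c(-c2ccc(OCOC)cc2OCOC)oc2cc(OCOC)c(I)c(O)c2c1=O
F2 | step 9 | (2E)-3-[2,4-bis(methoxymethoxy)phenyl]-1-[2,6-dihydroxy-4-(methoxymethoxy)phenyl]-2-{[(4S,5R)-2,2,5-trimethyl-5-(4-methylpent-3-enyl)-1,3-dioxolan-4-yl]methyl}prop-2-en-1-one | CC(C)=CCC[C@@](C)(OC1(C)C)[C@@H](O1)C/C(C(=O)c1c(O)cc(OCOC)cc1O)=C\c1ccc(OCOC)cc1OCOC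
F3 | step 10 | tert-butyl 2-methylbut-3-en-2-yl carbonate | CC(C)(C)OC(=O)OC(C)(C)C=C
F4 | step 6 | [(2S,3S)-3-methyl-3-(4-methylpent-3-enyl)oxiran-2-yl]methyl trifluoromethanesulfonate | FC(F)(F)S(=O)(=O)OC[C@@H]1O[C@@]1(C)CCC=C(C)C
F5 | step 6 | (2S,3S)-2-{3-[2,4-bis(methoxymethoxy)phenyl]prop-2-ynyl}-3-methyl-3-(4-methylpent-3-enyl)oxirane | COCOc1ccc(C#CC[C@@H]2O[C@@]2(C)CCC=C(C)C)c(OCOC)c1
F6 | step 2 | [(2R,3R)-3-methyl-3-(4-methylpent-3-enyl)oxiran-2-yl]methanol | OC[C@H]1O[C@]1(C)CCC=C(C)C
F7 | step 13 | 2-(2,4-dihydroxyphenyl)-5,7-dihydroxy-6-(3-methylbut-2-enyl)-3-{[(4S,5R)-2,2,5-trimethyl-5-(4-methylpent-3-enyl)-1,3-dioxolan-4-yl]methyl}chromen-4-one | CC(C)=CCC[C@@](C)(OC3(C)C)[C@@H](O3)Cc1c(-c2ccc(O)cc2O)oc2cc(O)c(CC=C(C)C)c(O)c2c1=O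
A1 | alternative 1 | 2-[2,4-bis(methoxymethoxy)phenyl]-3-[(2S,3R)-2-hydroxy-3,7-dimethyl-3-(triethylsilyloxy)oct-6-enyl]-5,7-bis(methoxymethoxy)-6-(3-methylbut-2-enyl)chromen-4-one | CC(C)=CCC[C@@](C)(O[Si](CC)(CC)CC)[C@@H](O)Cc1c(-c2ccc(OCOC)cc2OCOC)oc2cc(OCOC)c(CC=C(C)C)c(OCOC)c2c1=O
A2 | alternative 1 | (3Z,5S)-3-{[2,4-bis(methoxymethoxy)phenyl][2-bromo-3,5-bis(methoxymethoxy)-4-(3-methylbut-2-enyl)phenoxy]methylidene}-5-[(2R)-6-methyl-2-(triethylsilyloxy)hept-5-en-2-yl]oxolan-2-one | O=C1O[C@H]([C@](C)(O[Si](CC)(CC)CC)CCC=C(C)C)C/C1=C(/Oc1cc(OCOC)c(CC=C(C)C)c(OCOC)c1Br)c1ccc(OCOC)cc1OCOC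
A3 | alternative 2 | 2-[2,4-bis(methoxymethoxy)phenyl]-3-{(2S)-2-hydroxy-2-[(2R)-2-methyloxiran-2-yl]ethyl}-5,7-bis(methoxymethoxy)-6-(3-methylbut-2-enyl)chromen-4-one | C[C@@]1(CO1)[C@@H](O)Cc1c(-c2ccc(OCOC)cc2OCOC)oc2cc(OCOC)c(CC=C(C)C)c(OCOC)c2c1=O
A4 | alternative 2 | 2-[2,4-bis(methoxymethoxy)phenyl]-3-[(2S)-2-hydroxy-3-methylbut-3-enyl]-5,7-bis(methoxymethoxy)-6-(3-methylbut-2-enyl)chromen-4-one | C=C(C)[C@@H](O)Cc1c(-c2ccc(OCOC)cc2OCOC)oc2cc(OCOC)c(CC=C(C)C)c(OCOC)c2c1=O
A5 | alternative 3 | 2-[2,4-bis(methoxymethoxy)phenyl]-5,7-bis(methoxymethoxy)-6-(3-methylbut-2-enyl)-3-{[(4S,5R)-2,2,5-trimethyl-5-(4-methylpent-3-enyl)-1,3-dioxolan-4-yl]methyl}chromen-4-one | CC(C)=CCC[C@@](C)(OC3(C)C)[C@@H](O3)Cc1c(-c2ccc(OCOC)cc2OCOC)oc2cc(OCOC)c(CC=C(C)C)c(OCOC)c2c1=O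
A6 | alternative 3 | 6-hydroxy-2,4-bis(methoxymethoxy)-3-(3-methylbut-2-enyl)benzaldehyde | O=Cc1c(O)cc(OCOC)c(CC=C(C)C)c1OCOC
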